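At late times the midnight flask reads 55% and then 55% of E, a flat line. But the dawn flask, with half the J, stands at 37%, and “A true equilibrium would not depend on the catalyst loading”. So read J as a pulse that dies, and each plateau as what that pulse delivered.

all flasks: X 0.80 M
- midnight: Q 0.88 M; D 0.40 M; J 3.8 mM; the very flask that is asked about, followed so far
- dawn: Q 0.88 M; D 0.40 M; J 1.9 mM; run made earlier
- flask: Q 0.880 M; D 0.400 M; J 3.8 mM; time 10 h

midnight run (percent of the X charged)

| time / h | E / % |
|---|---|
| 0.667 | 43 |
| 1.00 | 49 |
| 2.00 | 52 |
| 3.00 | 54 |
| 5.00 | 55 |
| 8.00 | 55 |

dawn run (percent of the X charged)

| time / min | E / % |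
|---|---|
| 20.0 | 16 |
| 40.0 | 31 |
| 60.0 | 32 |
| 80.0 | 34 |
| 90.0 | 37 |
| 120 | 37 |

(each reading ± 1.5 percentage points)

- west: at 10 h take out 90% of the E then present, then wait 3.0 h
- south-west: change nothing and wait 3.0 h more
- north-west: at 10 h add J, 100% of the amount charged, then wait 3.0 h

- E, in percent of the X first charged, at 10 h
- which option adds most E ("none" when 2 percentage points or less is all one gets) (west / south-west / north-west / none)
- E present, with what was taken out counted in, in percent of the X first charged, after south-west
- E present, with what was taken out counted in, in percent of the X first charged, after north-west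

- E taken out counts as made
- the analysis behind the earlier runs scatters by 1.5 percentage points, standard deviation
- additions bring no volume worth counting

My own reckoning takes X as falling pseudo-first-order under J and Q, with one Q spent per E. Count the e-folds of X, the natural log of X charged over X left: 0.799 on the midnight plateau. Then replace the falling curve of q, the fraction of Q left, by the mean of its ends. On this count q ends at 50.0%, which gives 1.06, the dose number, the e-folds of X per unit of mean q that a charge of 3.8 mM of J delivers. As a check, the dawn flask ends at q = 66.4%, and a dose of 0.500 of the midnight one then gives 35.8% of E, against the reading of 37% with a scatter of 1.5 percentage points.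

The forecast says 55% at 10 h, 55% after waiting, and north-west as best, reaching 71%. A second dose that starts at q = 50.0% and ends where that figure puts it, 35.5%, gives me 71.4%.

The flask gives 53.7%, then 53.7% after south-west, and 64.9% after north-west, which adds 11 points.

    X + Q + J → J + E (k = 0.151 /M²/s)
    D + Q + J → J + G (k = 0.140 /M²/s)
    J → Z (k = 3.42 × 10⁻⁴ /s)

The forecast's north-west figure stands 6.1 points above the flask. At 10.0 h the flask holds Q at 27.9% of its charge, against the 50.0% of my count, with D down to 48.9% and G at 0.204 M. Start the second dose at that Q, let it fall by what E gains, and the same dose number gives 63.7%. The neighbour flask, charged with 0.53 M of Q, ends with Q at 21.9% of its own charge. That is a mean of 36.7% of the 0.880 M charge, so the dose number gives 32.2%, and the neighbour flask holds E at 35.2%.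

(The numbers in the tables were computed on assumed constants, noise included.)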